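The route cuts the aryl ether bond O1–C8a of the pyranone ring (ring C, flavanone numbering), not the usual O1–C2 bond. Ring A is a para-hydroquinone monomethyl ether (C8–OH para to C5–OMe) whose only unsubstituted carbon is C8a. Oxidative dearomatization of an open-chain phenol to its quinone monoketal reverses the polarity of C8a. The C2 hydroxyl then adds to C8a, and loss of methanol restores the aromatic ring, closing ring C and regenerating the C8 phenol in one operation. The precursor is an (S)-β-hydroxy ketone whose C2 stereocentre, set by asymmetric hydrogenation, is never touched by the ring closure.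

Key step: step 6

Remark: atoms are numbered as in a flavanone (O1, C2, C3, C4, C4a, C5–C8, C8a; ring A = benzo ring, ring B = 3,4-dimethoxyphenyl, ring C = pyranone). Compounds 1 and 5 are taken as commercial.

Step 1
Reactants: 1 2,3,4-trimethoxybenzaldehyde
Product: 2 5-bromo-2,3,4-trimethoxybenzaldehyde
Conditions: NBS (1.05 equiv), MeCN, rt
Reagents that add atoms: N-bromosuccinimide, O=C1CCC(=O)N1Br
Why: Electrophilic aromatic bromination should go to C5, which is para to the C2 methoxy group, ortho to the C4 methoxy group and meta to the formyl group, whereas C6 is ortho to the deactivating formyl group.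

Step 2
Reactants: 2 5-bromo-2,3,4-trimethoxybenzaldehyde
Product: 4 5-bromo-2,3,4-trimethoxyphenol, via aryl formate 3 (not isolated)
Conditions: mCPBA (1.3 equiv), CH2Cl2, rt; then K2CO3 (cat.), MeOH, rt
Reagents that add atoms: mCPBA, OOC(=O)c1cccc(Cl)c1
Why: Baeyer–Villiger (Dakin-type) oxidation, in which the electron-rich aryl group with ortho and para methoxy donors migrates in preference to hydrogen, followed by methanolysis of formate 3 to the phenol.

Step 3
Reactants: 5 ethyl 3-(3,4-dimethoxyphenyl)-3-oxopropanoate
Product: 6 ethyl (3S)-3-(3,4-dimethoxyphenyl)-3-hydroxypropanoate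
Conditions: H2 (50 atm), [RuCl(p-cymene)((R)-BINAP)]Cl (0.5 mol %), EtOH, 50 °C
Reagents that add atoms: none
Why: Noyori asymmetric hydrogenation of a β-keto ester through the ester-chelated ruthenium hydride; (R)-BINAP should deliver hydride to the face that gives (R)-3-hydroxybutanoates from acetoacetates, which for an aroylacetate carries the descriptor S because aryl outranks CH2CO2Et.

Step 4
Reactants: 6 ethyl (3S)-3-(3,4-dimethoxyphenyl)-3-hydroxypropanoate
Product: 7 (3S)-3-(3,4-dimethoxyphenyl)-3-hydroxy-N-methoxy-N-methylpropanamide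
Conditions: MeNH(OMe)·HCl (2 equiv), iPrMgCl (5 equiv), THF, −20 to 0 °C
Reagents that add atoms: N,O-dimethylhydroxylamine hydrochloride, CNOC.Cl
Why: Weinreb amide formation by aminolysis of the ester with the chloromagnesium amide; the carbinol is masked in the flask as its magnesium alkoxide and the stereocentre is not involved.

Step 5
Reactants: 4 5-bromo-2,3,4-trimethoxyphenol; 7 (3S)-3-(3,4-dimethoxyphenyl)-3-hydroxy-N-methoxy-N-methylpropanamide
Product: 11 (3S)-3-(3,4-dimethoxyphenyl)-3-hydroxy-1-(5-hydroxy-2,3,4-trimethoxyphenyl)propan-1-one, via dilithiated phenol 8 (not isolated), via chloromagnesium alkoxide 9 (not isolated), via tetrahedral adduct 10 (not isolated)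
Conditions: 4: MeLi (1.0 equiv) then t-BuLi (2.0 equiv), THF, −78 °C; 7: iPrMgCl (1.0 equiv), THF, −20 °C; combine, −78 to 0 °C; aq NH4Cl
Reagents that add atoms: none
Why: Halogen–lithium exchange followed by Weinreb ketone synthesis; chelated adduct 10 should hold until the quench, so there is no over-addition, the retro-aldol-prone β-hydroxy ketone appears only on work-up, and C2 stays S because the phenoxide and alkoxide are spectators.

Step 6
Reactants: 11 (3S)-3-(3,4-dimethoxyphenyl)-3-hydroxy-1-(5-hydroxy-2,3,4-trimethoxyphenyl)propan-1-one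
Product: 14 (2S)-2-(3,4-dimethoxyphenyl)-8-hydroxy-5,6,7-trimethoxy-2,3-dihydro-4H-chromen-4-one, via quinone monoketal 12 (not isolated), via 8aH-dienone tautomer 13 (not isolated)
Conditions: PhI(OAc)2 (1.0 equiv), MeOH, −20 °C; concentrate; PPTS (0.2 equiv), 4 Å MS, CH2Cl2, 0 °C to rt
Reagents that add atoms: methanol, CO (supplies the second methoxy group of ketal 12; either ketal methoxy group may be the one that remains at C5)
Why: Proposed new method: PhI(OAc)2 in MeOH dearomatizes the para-methoxyphenol of ring A to quinone monoketal 12, which turns C8a from a nucleophilic carbon ortho to the phenol into an electrophilic one, vinylogous to the ketal carbon C5 and β to the C4 ketone (polarity reversal). Mild acid then ionizes the ketal and the C2 hydroxyl adds to C8a in a 6-endo-trig closure of ring C with loss of methanol, giving 8aH-dienone 13, whose enolization restores the aromatic ring as the C8 phenol. The closest known reactions are the acid-promoted substitution of quinone monoketals by nucleophiles at the carbon α to the carbonyl and the conjugate addition of heteroatom nucleophiles next to the acyl group of 2-acyl-1,4-benzoquinones; an intramolecular alcohol version ending in a chroman-4-one has not been shown. No stereocentre is formed: the C2–O bond is never broken, so the S configuration from step 3 is carried over, and the transient C8a centre of 13 is erased on aromatization. The step needs attack at C8a and not at C5 or C7: C8a is the only unsubstituted carbon of ring A and the only one that closes a six-membered ring irreversibly, C7 is out of reach of the tether, and capture at C5 is only a reversible ketal exchange that the acid returns to the same cation. Consuming one equivalent of oxidant at low temperature before the acid is added should keep the product, itself a para-methoxyphenol, from being oxidized again.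

Compound list
1 | 2,3,4-trimethoxybenzaldehyde | O=Cc1ccc(OC)c(OC)c1OC | starting material
2 | 5-bromo-2,3,4-trimethoxybenzaldehyde | O=Cc1cc(Br)c(OC)c(OC)c1OC | intermediate
3 | 5-bromo-2,3,4-trimethoxyphenyl formate | O=COc1cc(Br)c(OC)c(OC)c1OC | intermediate (not isolated)
4 | 5-bromo-2,3,4-trimethoxyphenol | Oc1cc(Br)c(OC)c(OC)c1OC | intermediate
5 | ethyl 3-(3,4-dimethoxyphenyl)-3-oxopropanoate | CCOC(=O)CC(=O)c1ccc(OC)c(OC)c1 | starting material
6 | ethyl (3S)-3-(3,4-dimethoxyphenyl)-3-hydroxypropanoate | COc1ccc([C@@H](O)CC(=O)OCC)cc1OC | intermediate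
7 | (3S)-3-(3,4-dimethoxyphenyl)-3-hydroxy-N-methoxy-N-methylpropanamide | COc1ccc([C@@H](O)CC(=O)N(C)OC)cc1OC | intermediate
8 | lithium 5-lithio-2,3,4-trimethoxyphenolate | [Li]Oc1cc([Li])c(OC)c(OC)c1OC | intermediate (not isolated)
9 | chloromagnesium alkoxide of 7 | COc1ccc([C@@H](O[Mg]Cl)CC(=O)N(C)OC)cc1OC | intermediate (not isolated)
10 | tetrahedral N-methoxy-N-methyl hemiaminal adduct (lithium and magnesium salt, both epimers at the new carbon) | COc1ccc([C@@H](O[Mg]Cl)CC(O[Li])(N(C)OC)c2cc(O[Li])c(OC)c(OC)c2OC)cc1OC | intermediate (not isolated)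
11 | (3S)-3-(3,4-dimethoxyphenyl)-3-hydroxy-1-(5-hydroxy-2,3,4-trimethoxyphenyl)propan-1-one | COc1ccc([C@@H](O)CC(=O)c2cc(O)c(OC)c(OC)c2OC)cc1OC | intermediate
12 | 3-[(3S)-3-(3,4-dimethoxyphenyl)-3-hydroxypropanoyl]-4,4,5,6-tetramethoxycyclohexa-2,5-dien-1-one | COc1ccc([C@@H](O)CC(=O)C2=CC(=O)C(OC)=C(OC)C2(OC)OC)cc1OC | intermediate (not isolated)
13 | (2S)-2-(3,4-dimethoxyphenyl)-5,6,7-trimethoxy-2,3-dihydro-4H-chromene-4,8(8aH)-dione (both epimers at C8a) | COc1ccc([C@@H]2CC(=O)C3=C(OC)C(OC)=C(OC)C(=O)C3O2)cc1OC | intermediate (not isolated)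
14 | (2S)-2-(3,4-dimethoxyphenyl)-8-hydroxy-5,6,7-trimethoxy-2,3-dihydro-4H-chromen-4-one | COc1ccc([C@@H]2CC(=O)c3c(c(O)c(OC)c(OC)c3OC)O2)cc1OC | target

Total steps: 6. Longest linear sequence: 4 steps (steps 1, 2, 5, 6 or steps 3, 4, 5, 6).

Steps most likely to fail

Step 6. The dearomatized intermediate may be diverted before ring closure: hydrolysis of the ketal to the quinone, capture of methanol at C8a, or acid-induced ionization or dehydration at the electron-rich benzylic carbinol. The product may also be oxidized a second time. The fallback sets out from 11 and uses known acylquinone chemistry to form the same O1–C8a bond. Oxidative demethylation with PhI(OAc)2 in MeCN–H2O at 0 °C should give 5-[(3S)-3-(3,4-dimethoxyphenyl)-3-hydroxypropanoyl]-2,3-dimethoxy-1,4-benzoquinone F1. 2-Acyl-1,4-benzoquinones are known to take up heteroatom nucleophiles at the ring carbon next to the acyl group, so the C2 hydroxyl should add to C8a and tautomerize to (2S)-2-(3,4-dimethoxyphenyl)-5,8-dihydroxy-6,7-dimethoxychroman-4-one F2. The non-chelated C8 hydroxyl is then benzylated (BnBr, K2CO3, acetone, rt) to (2S)-8-benzyloxy-2-(3,4-dimethoxyphenyl)-5-hydroxy-6,7-dimethoxychroman-4-one F3. The chelated C5 hydroxyl is methylated (MeI, Ag2O, DMF) to (2S)-8-benzyloxy-2-(3,4-dimethoxyphenyl)-5,6,7-trimethoxychroman-4-one F4. Hydrogenolysis (H2, Pd/C, EtOAc) comes back to the route at 14.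

Step 5. Halogen–lithium exchange on the lithium phenoxide may be incomplete, the doubly lithiated species may precipitate, or it may deprotonate the amide α-CH2 in place of adding. The fallback replaces the unprotected dianion by a protected monoanion. It sets out from 4, which is silylated (TBSCl, imidazole, DMF) to (5-bromo-2,3,4-trimethoxyphenoxy)(tert-butyl)dimethylsilane F5. Exchange with t-BuLi (THF, −78 °C) and addition to alkoxide 9, made from 7 as in step 5, should give (3S)-1-[5-(tert-butyldimethylsilyloxy)-2,3,4-trimethoxyphenyl]-3-(3,4-dimethoxyphenyl)-3-hydroxypropan-1-one F6. Near-neutral cleavage of the aryl silyl ether (KHF2, MeOH, rt) comes back to the route at 11.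

Step 3. Enantioselection may be incomplete for this electron-rich aroylacetate, and the benzylic carbinol may solvolyse or racemize under the acidic ruthenium chloride catalyst. The fallback replaces asymmetric catalysis by enzymatic kinetic resolution. It sets out from 5, which NaBH4 (EtOH, 0 °C) reduces to racemic ethyl 3-(3,4-dimethoxyphenyl)-3-hydroxypropanoate F7. Burkholderia cepacia lipase with vinyl acetate in t-BuOMe should, by the usual empirical rule for secondary carbinols with a large aryl and a medium alkyl group, acylate the R alcohol to ethyl (3R)-3-acetoxy-3-(3,4-dimethoxyphenyl)propanoate F8. The unreacted S alcohol, separated by chromatography, is 6, where the fallback comes back to the route.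

Further compounds
F1 | step 6 | 5-[(3S)-3-(3,4-dimethoxyphenyl)-3-hydroxypropanoyl]-2,3-dimethoxy-1,4-benzoquinone | COc1ccc([C@@H](O)CC(=O)C2=CC(=O)C(OC)=C(OC)C2=O)cc1OC
F2 | step 6 | (2S)-2-(3,4-dimethoxyphenyl)-5,8-dihydroxy-6,7-dimethoxychroman-4-one | COc1ccc([C@@H]2CC(=O)c3c(c(O)c(OC)c(OC)c3O)O2)cc1OC
F3 | step 6 | (2S)-8-benzyloxy-2-(3,4-dimethoxyphenyl)-5-hydroxy-6,7-dimethoxychroman-4-one | COc1ccc([C@@H]2CC(=O)c3c(c(OCc4ccccc4)c(OC)c(OC)c3O)O2)cc1OC
F4 | step 6 | (2S)-8-benzyloxy-2-(3,4-dimethoxyphenyl)-5,6,7-trimethoxychroman-4-one | COc1ccc([C@@H]2CC(=O)c3c(c(OCc4ccccc4)c(OC)c(OC)c3OC)O2)cc1OC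
F5 | step 5 | (5-bromo-2,3,4-trimethoxyphenoxy)(tert-butyl)dimethylsilane | CC(C)(C)[Si](C)(C)Oc1cc(Br)c(OC)c(OC)c1OC
F6 | step 5 | (3S)-1-[5-(tert-butyldimethylsilyloxy)-2,3,4-trimethoxyphenyl]-3-(3,4-dimethoxyphenyl)-3-hydroxypropan-1-one | COc1ccc([C@@H](O)CC(=O)c2cc(O[Si](C)(C)C(C)(C)C)c(OC)c(OC)c2OC)cc1OC
F7 | step 3 | racemic ethyl 3-(3,4-dimethoxyphenyl)-3-hydroxypropanoate | CCOC(=O)CC(O)c1ccc(OC)c(OC)c1
F8 | step 3 | ethyl (3R)-3-acetoxy-3-(3,4-dimethoxyphenyl)propanoate | CCOC(=O)C[C@@H](OC(C)=O)c1ccc(OC)c(OC)c1
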